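## Analysis of the target

Target 20 is a 3,4-dihydronaphthalen-1(2H)-one. In tetralone numbering, ring B holds the C1 ketone, the C2 methylene, the C3 carbinol and the benzylic C4 methylene. Aromatic ring A (C4a to C8a) carries a 4-hydroxy-2-oxo-2H-pyran-6-yl group at C5, a 3-methylbutyl chain at C6 and a phenol at C8 that is hydrogen-bonded to the C1 carbonyl, so C7 is the only ring A carbon with a hydrogen. There is one stereocentre, C3, with (R) configuration. The aryl–pyranone axis at C5 has only the ring oxygen and a CH on the pyranone side, so it rotates freely and adds no second stereo-element. The C3 hydroxyl is β to the C1 ketone: acid or base can remove water across C2–C3, the enone formed tautomerises to a naphthalen-1-ol and the stereocentre is lost for good; the aldol can also revert. The 4-hydroxypyranone is a vinylogous carboxylic acid and an electrophilic lactone, and it quenches organometallic reagents unless it is masked. The difficulty is twofold: ring A has five substituents, three of them carbon groups on the adjacent atoms C4a, C5 and C6, and the only stereocentre sits in a labile β-hydroxy ketone that tolerates little chemistry once it exists. The route rests on reading ring B as a cyclic aldol, in which C2 is the methyl carbon of an acetyl group on C8a and C3 is the carbonyl carbon of an acetaldehyde arm on C4a.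

## Retrosynthetic reasoning

**20 to 19.** Only two O–C bonds of protecting groups are cut: the methyl ether at C8 and the benzyl ether on the pyranone oxygen. The methyl group survives organolithium and palladium chemistry and directs the lithiation used earlier. In 19 it lies peri to the C1 carbonyl, so a chelating boron Lewis acid can remove it at low temperature. The benzyl group masks the acidic pyranone hydroxyl through all metal-mediated steps and leaves under the same conditions. Only one mild operation therefore follows the making of the stereocentre.

**19 to 18.** The C2–C3 bond is cut. This is the one bond of ring B whose cleavage removes ring and stereocentre together and leaves an achiral precursor, keto-aldehyde 18, in which every ring A substituent is already in place. Cutting C1–C8a or C4–C4a instead would mean forming an aryl–carbon bond on a crowded ring with the stereocentre already in the chain. The forward reaction must enolise the acetyl group although the aldehyde α-methylene is more acidic, deliver the enolate to one face of the aldehyde, and stop at the aldol stage.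

**18 to 16 (through diol 17).** The aldehyde carbon is traced back to the internal carbon of a terminal alkene, with the C=C bond cut oxidatively. The allyl group of 16 is a robust carrier through the coupling steps, and the aldehyde, the most labile function of the route, appears only immediately before it is used.

**16 to 14 and 15.** The C4a–CH2 bond is cut to aryl bromide 14 and allylstannane 15. The bromine at C4a comes from the starting material, so no extra step is needed to place this handle.

**14 to 7 and 13.** The C5–pyranone bond is cut to aryl iodide 7 and pyranonyl stannane 13. Bringing in the pyranone as a finished unit is convergent and avoids building a heterocycle on a carbonyl flanked by two ortho groups. The iodide reacts before the bromide, which fixes the order of the two couplings.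

**13 to 12 to 11 to 8.** The C–Sn bond of 13 comes from the C–Cl bond of 12, the benzyl ether of 12 from the hydroxyl of 11, and the ring of 11 from two molecules of malonyl dichloride 8 (through 9 and 10).

**7 to 6.** The C5–I bond is cut. C5 is para to the methoxy group, so an electrophilic iodination should place the halogen there.

**6 to 3 (through 4 and 5).** The C8a–acetyl bond is cut. C8a lies between the methoxy group and the bromine of 3, which makes its hydrogen the most acidic one on the ring, so the acetyl group can enter by directed metalation and acylation.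

**3 to 1 and 2.** The C6–alkyl bond is cut to the symmetric dibromide 1 and Grignard reagent 2. Because 1 is symmetric, the first coupling needs no regiocontrol. The bromine that remains serves twice: as acidifying neighbour for the metalation and later as the handle for the C4a arm.

## Alternatives that were turned down

**Alternative 1:** Here ring A is cut, not ring B, at C4a–C5 and C8–C8a. Ring B arrives as the enantiopure sulfinyl enone A2, and C5 to C8 come from the glutaconate diester A3. In the forward key step the dienolate of A3 adds through the carbon that becomes C5 to the β-carbon (C4a) of A2. The sulfinyl-stabilised enolate carbon (C8a) then acylates on the distal ester to form C8–C8a, and sulfoxide elimination with enolisation aromatises the new ring to give A1.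
- For it: the substitution pattern of ring A follows from connectivity alone, with no halogenation regiochemistry and no hindered coupling for the alkyl chain, and the stereocentre is present early as a silyl ether. On regiocontrol of ring A it is stronger than the chosen route.
- Against it: A1 carries an allyl ester at C5, not the pyranone. The carboxyl group must be freed, activated, extended by four carbons and cyclised on a carbonyl with two ortho neighbours, which costs at least four further steps.
- Against it: A2 is a β-silyloxy ketone that can lose its oxygen group by E1cB elimination under the basic annulation conditions and end as a phenol. Its enantioselective preparation is itself several steps, and the final desilylation carries the same dehydration risk as the last step of the chosen route.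
- Comparison: the chosen route is shorter and makes the stereocentre in the second-to-last step, so it is not carried through basic chemistry.

**Alternative 2:** Both anchors of ring B on ring A (C4a–C4 and C8a–C1) are cut at once, back to the aryne precursor A5 and methyl acetoacetate A6. In the forward key step fluoride sets free the aryne. The enolate carbon of A6 adds to C4a, the aryne carbon remote from the methoxy group, the aryl anion at C8a attacks the ketone carbonyl, and the four-membered ring fragments to give A4.
- For it: two C–C bonds form in one step with built-in regiocontrol and without an organolithium. For placing the two anchors it is as good as, or shorter than, steps 2, 8 and 9 of the chosen route.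
- Against it: it closes no ring and makes no stereocentre. A4 has no substituent at C5, so the halogenation with its regiochemical question and the pyranone coupling still follow.
- Against it: the arm is at the ester oxidation level. It cannot be reduced selectively to the aldehyde beside the ketone, and under base it would undergo Claisen closure to an achiral, fully aromatic 1,3-dioxygenated naphthalene. A5 also needs several steps.
- Comparison: at best this is a longer way to 18 that still depends on the same aldol; the chosen route takes the aldehyde oxidation state directly from an alkene.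

**Alternative 3:** The C4–C4a bond is cut and ring B is traced to the cyclobutanol A8. In the forward key step zerovalent palladium adds to the C4a–Br bond and the tertiary alkoxide binds the metal. β-Carbon elimination opens one of the two enantiotopic cyclobutane bonds under control of a chiral ligand, and reductive elimination forms C4–C4a to give A7.
- For it: A8 would come in one step from aryllithium 4 and a 3-alkoxycyclobutanone, so the way to A7 is shorter than the way to 19. C3 is born protected, nothing is reversible and no acidic aldehyde is involved. On step count, and on robustness of the stereocentre at the moment it is made, this alternative is stronger.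
- Against it: the alkylpalladium species formed after ring opening has a β-benzyloxy group and a β-hydrogen, so β-alkoxide and β-hydride elimination compete with reductive elimination from a seven-membered palladacycle.
- Against it: the two diastereomers of A8 may be desymmetrised with different selectivity.
- Against it: A7 lacks the pyranone. Iodination at C5 and the hindered coupling would have to be run on a β-benzyloxy ketone, which can lose its benzyloxy group by E1cB elimination under the fluoride or base of the coupling, and the secondary alkyl benzyl ether needs harsher cleavage than the ethers of 19.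
- Comparison: the chosen route pays about two more steps, and in return completes ring A while the material is still achiral and robust, so only one mild deprotection follows the stereocentre.

Key step: step 10

Remark on the chemistry: the sense of induction of the zinc catalyst is assumed to follow the intermolecular aldol of acetophenone. With the CIP ranking at C3 of 19 taken into account (CH2C=O outranks CH2Ar), this points to the (R,R)-ligand. Both antipodes of the ligand are available, and the configuration of 19 is to be confirmed by Mosher ester analysis before the ligand is fixed.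

## Route

Step 1
Reactants: 1 3,5-dibromoanisole; 2 (3-methylbutyl)magnesium bromide
Product: 3 1-bromo-3-methoxy-5-(3-methylbutyl)benzene
Conditions: Pd(dppf)Cl2 (2 mol%), THF, 0 → 25 °C; 1 in excess (1.5 equiv), 2 added slowly
Reagents that add atoms: none
Why: Kumada–Corriu coupling; the wide-bite-angle dppf ligand makes reductive elimination of the primary alkyl–aryl palladium species faster than β-hydride elimination. Excess 1 and slow addition of 2 should hold the reaction at the mono stage, and the new alkyl group makes the second C–Br bond slightly less reactive than the first.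

Step 2
Reactants: 3 1-bromo-3-methoxy-5-(3-methylbutyl)benzene
Product: 6 1-[2-bromo-6-methoxy-4-(3-methylbutyl)phenyl]ethan-1-one, via aryllithium 4 (not isolated), via lithium hemiaminalate 5 (not isolated)
Conditions: LiN(i-Pr)2 (1.1 equiv), THF, −78 °C; MeC(O)N(OMe)Me, −78 → −40 °C; 1 M HCl
Reagents that add atoms: N-methoxy-N-methylacetamide, CC(=O)N(C)OC
Why: Directed ortho-metalation: the hydrogen between methoxy and bromine is the most acidic on the ring, and at −78 °C aryllithium 4 should not lose LiBr to an aryne. Acylation by the N-methoxy-N-methyl amide stops at chelate 5, which gives the ketone only on acidic work-up, so no tertiary alcohol forms.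

Step 3
Reactants: 6 1-[2-bromo-6-methoxy-4-(3-methylbutyl)phenyl]ethan-1-one
Product: 7 1-[2-bromo-3-iodo-6-methoxy-4-(3-methylbutyl)phenyl]ethan-1-one
Conditions: N-iodosuccinimide (1.1 equiv), CF3CO2H/MeCN, 25 °C, dark
Reagents that add atoms: N-iodosuccinimide, O=C1CCC(=O)N1I
Why: Electrophilic aromatic iodination. C5 is para to the methoxy group; C7, the only other free position, is ortho to it and screened by the O-methyl group, which the neighbouring acetyl group turns toward C7. The twisted acetyl group is meta to both positions and does not change the preference.

Step 4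
Reactants: 8 malonyl dichloride (two molecules)
Product: 11 6-chloro-4-hydroxy-2H-pyran-2-one, via pyranone acid chloride 9 (not isolated), via pyranone carboxylic acid 10 (not isolated)
Conditions: neat, 25 °C, several days; then H2O/dioxane, 50 °C
Reagents that add atoms: none
Why: Self-condensation of malonyl dichloride through its chlorocarbonyl ketene to the 6-chloro-4-hydroxypyranone acid chloride is a long-known reaction. Hydrolysis gives a vinylogous β-keto acid that should lose CO2 on gentle warming.

Step 5
Reactants: 11 6-chloro-4-hydroxy-2H-pyran-2-one
Product: 12 4-(benzyloxy)-6-chloro-2H-pyran-2-one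
Conditions: BnOH, PPh3, diisopropyl azodicarboxylate, THF, 0 → 25 °C
Reagents that add atoms: benzyl alcohol, OCc1ccccc1
Why: Mitsunobu O-alkylation with the acidic pyranone hydroxyl as pronucleophile; it reacts at oxygen and avoids the C-benzylation that competes under basic alkylation. No free alkoxide is present that could displace the chloride at C6.

Step 6
Reactants: 12 4-(benzyloxy)-6-chloro-2H-pyran-2-one
Product: 13 4-(benzyloxy)-6-(trimethylstannyl)-2H-pyran-2-one
Conditions: Me3Sn–SnMe3 (1.2 equiv), Pd(PPh3)4 (5 mol%), dioxane, 90 °C
Reagents that add atoms: hexamethylditin, C[Sn](C)(C)[Sn](C)(C)C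
Why: Palladium-catalysed stannylation of a halopyranone with a distannane, a reaction known for bromopyranones; the C6–Cl bond is activated like a vinylogous acid chloride and should add readily to zerovalent palladium. A small excess of distannane limits homocoupling.

Step 7
Reactants: 7 1-[2-bromo-3-iodo-6-methoxy-4-(3-methylbutyl)phenyl]ethan-1-one; 13 4-(benzyloxy)-6-(trimethylstannyl)-2H-pyran-2-one
Product: 14 6-[3-acetyl-2-bromo-4-methoxy-6-(3-methylbutyl)phenyl]-4-(benzyloxy)-2H-pyran-2-one
Conditions: Pd(PPh3)4 (10 mol%), CuI (20 mol%), CsF (2 equiv), DMF, 45 °C
Reagents that add atoms: none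
Why: Stille coupling with copper and fluoride co-promotion. Oxidative addition takes the C–I bond and leaves C–Br; monovalent copper speeds transmetalation between the two hindered partners and fluoride removes tin as Me3SnF. Ketone, bromide and pyranone are inert under these neutral conditions.

Step 8
Reactants: 14 6-[3-acetyl-2-bromo-4-methoxy-6-(3-methylbutyl)phenyl]-4-(benzyloxy)-2H-pyran-2-one; 15 allyltributylstannane
Product: 16 6-[3-acetyl-4-methoxy-6-(3-methylbutyl)-2-(prop-2-en-1-yl)phenyl]-4-(benzyloxy)-2H-pyran-2-one
Conditions: Pd(P(t-Bu)3)2 (5 mol%), CsF (2 equiv), dioxane, 80 °C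
Reagents that add atoms: none
Why: Stille allylation with the bulky, electron-rich P(t-Bu)3 ligand, which is known to couple hindered aryl bromides; the ortho acetyl group also activates the C–Br bond. Moderate temperature and short reaction time limit migration of the double bond into conjugation.

Step 9
Reactants: 16 6-[3-acetyl-4-methoxy-6-(3-methylbutyl)-2-(prop-2-en-1-yl)phenyl]-4-(benzyloxy)-2H-pyran-2-one
Product: 18 2-[2-acetyl-6-(4-benzyloxy-2-oxo-2H-pyran-6-yl)-3-methoxy-5-(3-methylbutyl)phenyl]acetaldehyde, via diol 17 (not isolated)
Conditions: OsO4 (2 mol%), NaIO4 (4 equiv), 2,6-lutidine (2 equiv), dioxane/H2O 3:1, 0 → 25 °C; product used at once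
Reagents that add atoms: osmium tetroxide, O=[Os](=O)(=O)=O (delivers the oxygen atom and is regenerated by sodium periodate, [Na+].[O-]I(=O)(=O)=O)
Why: Lemieux–Johnson oxidation. OsO4 should dihydroxylate the unhindered monosubstituted alkene much faster than the electron-poor conjugated pyranone double bonds, and periodate cleaves diol 17 to the aldehyde with loss of formaldehyde. 2,6-Lutidine keeps the medium near neutral.

Step 10
Reactants: 18 2-[2-acetyl-6-(4-benzyloxy-2-oxo-2H-pyran-6-yl)-3-methoxy-5-(3-methylbutyl)phenyl]acetaldehyde
Product: 19 4-(benzyloxy)-6-[(7R)-7-hydroxy-4-methoxy-2-(3-methylbutyl)-5-oxo-5,6,7,8-tetrahydronaphthalen-1-yl]-2H-pyran-2-one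
Conditions: (R,R)-ProPhenol (10 mol%), ZnEt2 (20 mol%), Ph3P=S (15 mol%), 4 Å molecular sieves, THF, −20 °C, 0.02 M, slow addition of 18; pH 7 buffer at −20 °C
Reagents that add atoms: none
Why: Proposed new method: the closest known reaction is the direct aldol addition of aryl methyl ketones to aldehydes catalysed by the dinuclear zinc complex of ProPhenol, which is established between two molecules but not as a ring closure onto a tethered, α-unbranched arylacetaldehyde. The complex formed from the ligand and two equivalents of ZnEt2 has a basic zinc centre that deprotonates the C8a acetyl group to a zinc enolate and a Lewis-acidic zinc centre that binds the aldehyde of the C4a arm; C2 then adds to C3, and the zinc aldolate is protonated by the next molecule of 18, which releases the catalyst. Ring B closes in the 6-(enolendo)-exo-trig mode, which is stereoelectronically favoured. The C3 stereocentre is set by the chiral bimetallic pocket, which exposes one enantioface of the bound aldehyde to the enolate; there is no other stereocentre and the aryl–pyranone axis rotates freely, so the catalyst is the only control element. The step needs site selectivity between two enolisable positions: the aldehyde α-methylene is the more acidic, but its enolate cannot close a ring through carbon because a four-membered ring would result, so it returns by proton transfer and only the ketone enolate leads to product. Intermolecular self-aldol of the aldehyde is held back by high dilution and slow addition of 18. Low temperature and a cold buffered quench keep the zinc aldolate from retro-aldol cleavage and from dehydration to the naphthol.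

Step 11
Reactants: 19 4-(benzyloxy)-6-[(7R)-7-hydroxy-4-methoxy-2-(3-methylbutyl)-5-oxo-5,6,7,8-tetrahydronaphthalen-1-yl]-2H-pyran-2-one
Product: 20 4-hydroxy-6-[(7R)-4,7-dihydroxy-2-(3-methylbutyl)-5-oxo-5,6,7,8-tetrahydronaphthalen-1-yl]-2H-pyran-2-one
Conditions: BCl3 (6 equiv), pentamethylbenzene (3 equiv), CH2Cl2, −78 °C; pH 7 buffer at −78 °C
Reagents that add atoms: none
Why: Lewis-acid ether cleavage. BCl3 chelates between the C1 carbonyl and the peri C8 methoxy group and should cleave this methyl ether fast at −78 °C; with pentamethylbenzene as a non-basic benzyl cation trap it should also remove the benzyl group from the pyranone oxygen. The C3 hydroxyl only forms a borate that is hydrolysed on work-up, no base is present, and the stereocentre is not touched.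

## Compound list

1 | 3,5-dibromoanisole | COc1cc(Br)cc(Br)c1 | starting material
2 | (3-methylbutyl)magnesium bromide | CC(C)CC[Mg]Br | starting material
3 | 1-bromo-3-methoxy-5-(3-methylbutyl)benzene | COc1cc(Br)cc(CCC(C)C)c1 | intermediate
4 | [2-bromo-6-methoxy-4-(3-methylbutyl)phenyl]lithium | [Li]c1c(Br)cc(CCC(C)C)cc1OC | intermediate
5 | lithium 1-[2-bromo-6-methoxy-4-(3-methylbutyl)phenyl]-1-[methoxy(methyl)amino]ethan-1-olate | CC(O[Li])(N(C)OC)c1c(Br)cc(CCC(C)C)cc1OC | intermediate
6 | 1-[2-bromo-6-methoxy-4-(3-methylbutyl)phenyl]ethan-1-one | CC(=O)c1c(Br)cc(CCC(C)C)cc1OC | intermediate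
7 | 1-[2-bromo-3-iodo-6-methoxy-4-(3-methylbutyl)phenyl]ethan-1-one | CC(=O)c1c(Br)c(I)c(CCC(C)C)cc1OC | intermediate
8 | malonyl dichloride | ClC(=O)CC(=O)Cl | starting material
9 | 6-chloro-4-hydroxy-2-oxo-2H-pyran-3-carbonyl chloride | O=C(Cl)c1c(O)cc(Cl)oc1=O | intermediate
10 | 6-chloro-4-hydroxy-2-oxo-2H-pyran-3-carboxylic acid | OC(=O)c1c(O)cc(Cl)oc1=O | intermediate
11 | 6-chloro-4-hydroxy-2H-pyran-2-one | Oc1cc(Cl)oc(=O)c1 | intermediate
12 | 4-(benzyloxy)-6-chloro-2H-pyran-2-one | O=c1cc(OCc2ccccc2)cc(Cl)o1 | intermediate
13 | 4-(benzyloxy)-6-(trimethylstannyl)-2H-pyran-2-one | C[Sn](C)(C)c1cc(OCc2ccccc2)cc(=O)o1 | intermediate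
14 | 6-[3-acetyl-2-bromo-4-methoxy-6-(3-methylbutyl)phenyl]-4-(benzyloxy)-2H-pyran-2-one | CC(=O)c1c(Br)c(-c2cc(OCc3ccccc3)cc(=O)o2)c(CCC(C)C)cc1OC | intermediate
15 | allyltributylstannane | C=CC[Sn](CCCC)(CCCC)CCCC | starting material
16 | 6-[3-acetyl-4-methoxy-6-(3-methylbutyl)-2-(prop-2-en-1-yl)phenyl]-4-(benzyloxy)-2H-pyran-2-one | CC(=O)c1c(CC=C)c(-c2cc(OCc3ccccc3)cc(=O)o2)c(CCC(C)C)cc1OC | intermediate
17 | 6-[3-acetyl-2-(2,3-dihydroxypropyl)-4-methoxy-6-(3-methylbutyl)phenyl]-4-(benzyloxy)-2H-pyran-2-one (racemic at the carbinol) | CC(=O)c1c(CC(O)CO)c(-c2cc(OCc3ccccc3)cc(=O)o2)c(CCC(C)C)cc1OC | intermediate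
18 | 2-[2-acetyl-6-(4-benzyloxy-2-oxo-2H-pyran-6-yl)-3-methoxy-5-(3-methylbutyl)phenyl]acetaldehyde | CC(=O)c1c(CC=O)c(-c2cc(OCc3ccccc3)cc(=O)o2)c(CCC(C)C)cc1OC | intermediate
19 | 4-(benzyloxy)-6-[(7R)-7-hydroxy-4-methoxy-2-(3-methylbutyl)-5-oxo-5,6,7,8-tetrahydronaphthalen-1-yl]-2H-pyran-2-one | CC(C)CCc1cc(OC)c2c(c1-c1cc(OCc3ccccc3)cc(=O)o1)C[C@@H](O)CC2=O | intermediate
20 | 4-hydroxy-6-[(7R)-4,7-dihydroxy-2-(3-methylbutyl)-5-oxo-5,6,7,8-tetrahydronaphthalen-1-yl]-2H-pyran-2-one, i.e. (3R)-3,8-dihydroxy-5-(4-hydroxy-2-oxo-2H-pyran-6-yl)-6-(3-methylbutyl)-3,4-dihydronaphthalen-1(2H)-one | CC(C)CCc1cc(O)c2c(c1-c1cc(O)cc(=O)o1)C[C@@H](O)CC2=O | target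

## Step count and least certain steps

Total: 11 steps. Longest linear sequence: 8 steps (steps 1, 2, 3, 7, 8, 9, 10 and 11 from 1). The stannane branch (steps 4, 5 and 6) joins at step 7 and is also 8 steps to 20.

**Step 10 (key step).**
- What may go wrong: the catalyst may be tied up by enolisation of the arylacetaldehyde, which is the more acidic site and can form a zinc enolate chelated by the neighbouring acetyl oxygen. Intermolecular self-aldol of the aldehyde may overtake the ring closure. The tether may impose a geometry in which the chiral pocket discriminates the aldehyde faces poorly, or in the opposite sense to the intermolecular model. The zinc aldolate may dehydrate to the naphthol or revert, which erodes the enantiomeric purity.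
- Fallback (known chemistry), from 16 back to 19:
  - The methyl ketone of 16 is converted with LiN(SiMe3)2 and Me3SiCl (THF, −78 °C) into the trimethylsilyl enol ether F1. N-Bromosuccinimide turns this into the α-bromo ketone F2.
  - Lemieux–Johnson cleavage as in step 9 gives the bromo keto-aldehyde F3. In F3 the nucleophilic carbon is defined by the C–Br bond and no longer by acidity.
  - SmI2 (2 equiv, THF, −78 °C) reduces the C–Br bond to a samarium enolate, which closes ring B in an intramolecular Reformatsky-type aldol and gives the racemic aldol F4.
  - F4 is resolved by lipase-catalysed transesterification with vinyl acetate. The enzyme is chosen so that the (S)-alcohol is acylated to the acetate F5 and the (R)-alcohol 19 is left. The price is the loss of half of the material.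

**Step 11.**
- What may go wrong: dehydration of the β-hydroxy ketone through its borate under the Lewis acid, above all if the pyranone benzyl ether is cleaved slowly and the mixture has to be warmed.
- Fallback, from 14 back to 20:
  - One equivalent of BCl3 at −78 °C cleaves only the methyl ether ortho to the acetyl group of 14 and gives the phenol F6. Benzyl bromide and K2CO3 in DMF give the bis(benzyl ether) F7.
  - Steps 8, 9 and 10 are repeated in this series: the allyl compound F8, the keto-aldehyde F9 and the aldol F10.
  - Both benzyl groups are removed by hydrogenolysis (H2, Pd/C, ethyl acetate), which is neutral and uses no Lewis acid.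

**Step 3.**
- What may go wrong: attack at C7 instead of C5, because C5 is flanked by bromine and the alkyl chain and iodine is a large electrophile; α-iodination of the methyl ketone under acid.
- Fallback, from 3 back to 16:
  - 3 is brominated with N-bromosuccinimide in acetonitrile, which in 3,5-disubstituted anisoles goes to the para position, to give 1,2-dibromo-5-methoxy-3-(3-methylbutyl)benzene F11.
  - Lithiation between methoxy and bromine and acylation as in step 2 (the aryllithium F12, the lithium hemiaminalate F13) give the dibromo ketone F14.
  - The two C–Br bonds are then told apart by electronics instead of by the kind of halogen. The one ortho to the acetyl group should add to zerovalent palladium first and is coupled with 15 to give the allyl bromide F15.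
  - The remaining C5–Br bond is coupled with 13 under the conditions of step 8 to give 16.

**Step 7 (with step 6).**
- What may go wrong: protodestannylation or homocoupling of stannane 13 during its preparation or use; slow transmetalation at an iodide with two ortho substituents.
- Fallback, from 7 and 12 back to 14; it reverses the polarity and omits step 6:
  - Zinc dust with LiCl in THF inserts into the C–I bond of 7, with the C–Br bond and the ketone tolerated, and gives the arylzinc iodide F16.
  - F16 is coupled with the chloropyranone 12 in a Negishi reaction (Pd(OAc)2, SPhos, THF).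

**Step 9 (with step 8).**
- What may go wrong: migration of the allyl double bond into conjugation in step 8; self-condensation or premature, racemic aldol closure of 18 during the aqueous oxidative cleavage and its work-up, which would lower the enantiomeric purity reached in step 10.
- Fallback, from 14 back to 18; it replaces steps 8 and 9:
  - Suzuki–Miyaura coupling of 14 with (E)-2-(2-ethoxyethenyl)-4,4,5,5-tetramethyl-1,3,2-dioxaborolane (Pd(dppf)Cl2, CsF, dioxane, 80 °C) gives the enol ether F17, which can be stored.
  - Brief treatment with dilute aqueous HCl in THF at 0 °C releases 18 immediately before the aldol step, with no oxidant and no amine present.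

## Further compounds

F1 | step 10 | 4-(benzyloxy)-6-[4-methoxy-6-(3-methylbutyl)-2-(prop-2-en-1-yl)-3-{1-[(trimethylsilyl)oxy]ethenyl}phenyl]-2H-pyran-2-one | C=C(O[Si](C)(C)C)c1c(CC=C)c(-c2cc(OCc3ccccc3)cc(=O)o2)c(CCC(C)C)cc1OC
F2 | step 10 | 4-(benzyloxy)-6-[3-(bromoacetyl)-4-methoxy-6-(3-methylbutyl)-2-(prop-2-en-1-yl)phenyl]-2H-pyran-2-one | BrCC(=O)c1c(CC=C)c(-c2cc(OCc3ccccc3)cc(=O)o2)c(CCC(C)C)cc1OC
F3 | step 10 | 2-[6-(4-benzyloxy-2-oxo-2H-pyran-6-yl)-2-(bromoacetyl)-3-methoxy-5-(3-methylbutyl)phenyl]acetaldehyde | BrCC(=O)c1c(CC=O)c(-c2cc(OCc3ccccc3)cc(=O)o2)c(CCC(C)C)cc1OC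
F4 | step 10 | racemic 4-(benzyloxy)-6-[7-hydroxy-4-methoxy-2-(3-methylbutyl)-5-oxo-5,6,7,8-tetrahydronaphthalen-1-yl]-2H-pyran-2-one | CC(C)CCc1cc(OC)c2c(c1-c1cc(OCc3ccccc3)cc(=O)o1)CC(O)CC2=O
F5 | step 10 | (2S)-8-(4-benzyloxy-2-oxo-2H-pyran-6-yl)-5-methoxy-7-(3-methylbutyl)-4-oxo-1,2,3,4-tetrahydronaphthalen-2-yl acetate | CC(C)CCc1cc(OC)c2c(c1-c1cc(OCc3ccccc3)cc(=O)o1)C[C@H](OC(C)=O)CC2=O
F6 | step 11 | 6-[3-acetyl-2-bromo-4-hydroxy-6-(3-methylbutyl)phenyl]-4-(benzyloxy)-2H-pyran-2-one | CC(=O)c1c(Br)c(-c2cc(OCc3ccccc3)cc(=O)o2)c(CCC(C)C)cc1O
F7 | step 11 | 6-[3-acetyl-4-(benzyloxy)-2-bromo-6-(3-methylbutyl)phenyl]-4-(benzyloxy)-2H-pyran-2-one | CC(=O)c1c(Br)c(-c2cc(OCc3ccccc3)cc(=O)o2)c(CCC(C)C)cc1OCc1ccccc1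
F8 | step 11 | 6-[3-acetyl-4-(benzyloxy)-6-(3-methylbutyl)-2-(prop-2-en-1-yl)phenyl]-4-(benzyloxy)-2H-pyran-2-one | CC(=O)c1c(CC=C)c(-c2cc(OCc3ccccc3)cc(=O)o2)c(CCC(C)C)cc1OCc1ccccc1
F9 | step 11 | 2-[2-acetyl-3-(benzyloxy)-6-(4-benzyloxy-2-oxo-2H-pyran-6-yl)-5-(3-methylbutyl)phenyl]acetaldehyde | CC(=O)c1c(CC=O)c(-c2cc(OCc3ccccc3)cc(=O)o2)c(CCC(C)C)cc1OCc1ccccc1
F10 | step 11 | 4-(benzyloxy)-6-[(7R)-4-(benzyloxy)-7-hydroxy-2-(3-methylbutyl)-5-oxo-5,6,7,8-tetrahydronaphthalen-1-yl]-2H-pyran-2-one | CC(C)CCc1cc(OCc2ccccc2)c2c(c1-c1cc(OCc3ccccc3)cc(=O)o1)C[C@@H](O)CC2=O
F11 | step 3 | 1,2-dibromo-5-methoxy-3-(3-methylbutyl)benzene | COc1cc(Br)c(Br)c(CCC(C)C)c1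
F12 | step 3 | [2,3-dibromo-6-methoxy-4-(3-methylbutyl)phenyl]lithium | [Li]c1c(Br)c(Br)c(CCC(C)C)cc1OC
F13 | step 3 | lithium 1-[2,3-dibromo-6-methoxy-4-(3-methylbutyl)phenyl]-1-[methoxy(methyl)amino]ethan-1-olate | CC(O[Li])(N(C)OC)c1c(Br)c(Br)c(CCC(C)C)cc1OC
F14 | step 3 | 1-[2,3-dibromo-6-methoxy-4-(3-methylbutyl)phenyl]ethan-1-one | CC(=O)c1c(Br)c(Br)c(CCC(C)C)cc1OC
F15 | step 3 | 1-[3-bromo-6-methoxy-4-(3-methylbutyl)-2-(prop-2-en-1-yl)phenyl]ethan-1-one | CC(=O)c1c(CC=C)c(Br)c(CCC(C)C)cc1OC
F16 | step 7 | [3-acetyl-2-bromo-4-methoxy-6-(3-methylbutyl)phenyl]zinc iodide | CC(=O)c1c(Br)c([Zn]I)c(CCC(C)C)cc1OC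
F17 | step 9 | 6-{3-acetyl-2-[(E)-2-ethoxyethenyl]-4-methoxy-6-(3-methylbutyl)phenyl}-4-(benzyloxy)-2H-pyran-2-one | CC(=O)c1c(/C=C/OCC)c(-c2cc(OCc3ccccc3)cc(=O)o2)c(CCC(C)C)cc1OC
A1 | alternative 1 | allyl (7R)-4-hydroxy-2-(3-methylbutyl)-5-oxo-7-(tert-butyldimethylsilyloxy)-5,6,7,8-tetrahydronaphthalene-1-carboxylate | CC(C)CCc1cc(O)c2c(c1C(=O)OCC=C)C[C@@H](O[Si](C)(C)C(C)(C)C)CC2=O
A2 | alternative 1 | (5R)-5-(tert-butyldimethylsilyloxy)-2-(4-methylbenzenesulfinyl)cyclohex-2-en-1-one (configuration at sulfur not fixed) | O=C1C[C@H](O[Si](C)(C)C(C)(C)C)CC=C1S(=O)c1ccc(C)cc1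
A3 | alternative 1 | 1-methyl 5-(prop-2-en-1-yl) 3-(3-methylbutyl)pent-2-enedioate | COC(=O)C=C(CCC(C)C)CC(=O)OCC=C
A4 | alternative 2 | methyl 2-[2-acetyl-3-methoxy-5-(3-methylbutyl)phenyl]acetate | COC(=O)Cc1cc(CCC(C)C)cc(OC)c1C(C)=O
A5 | alternative 2 | 3-methoxy-5-(3-methylbutyl)-2-(trimethylsilyl)phenyl trifluoromethanesulfonate | COc1cc(CCC(C)C)cc(OS(=O)(=O)C(F)(F)F)c1[Si](C)(C)C
A6 | alternative 2 | methyl acetoacetate | CC(=O)CC(=O)OC
A7 | alternative 3 | (3R)-3-(benzyloxy)-8-methoxy-6-(3-methylbutyl)-3,4-dihydronaphthalen-1(2H)-one | CC(C)CCc1cc(OC)c2c(c1)C[C@@H](OCc1ccccc1)CC2=O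
A8 | alternative 3 | 3-(benzyloxy)-1-[2-bromo-6-methoxy-4-(3-methylbutyl)phenyl]cyclobutan-1-ol (relative configuration not fixed) | COc1cc(CCC(C)C)cc(Br)c1C1(O)CC(OCc2ccccc2)C1
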